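## Structural features

Compound 16 is an achiral assembly of three benzene rings. Ring A carries a methoxy group on C1, a free hydroxyl on C3, a 4-hydroxybenzyl group on C4 (ring C, joined through the methylene C7) and a 2-(2-hydroxyphenyl)ethyl group on C5 (ring B, joined through the bridge Ca–Cb); C2 and C6 carry hydrogen. There is no stereocentre, so every problem is one of regiochemistry. The real difficulty is the contiguous C3–C4–C5 array (hydroxyl, benzyl, phenethyl) on an electron-rich ring, together with the need to tell apart the two meta-related oxygens on C1 and C3. Benzylation of a preformed 5-alkylresorcinol monomethyl ether would face three activated positions (C2, C4, C6), and methylation of a free resorcinol would not distinguish the two oxygens. The three phenols and the electron-rich ring A are sensitive to oxidants and electrophiles, so the phenols are best kept masked until the last step; the diarylmethane and the ethano bridge are robust. The feature used by the key step is the chain C7–C4–C3–C2–C1–C6–C5–Ca, which carries oxygen on C3 and C1 and is the carbon skeleton of a 3,5,7-triketo acid with C7 as carboxyl carbon. An aldol bond between C4 and C5 folds this chain into ring A with all four substituents in place. The surviving carboxyl carbon C7, tied to the C3 oxygen, both differentiates the two oxygens and offers the electrophile to which ring C is attached.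

## Logic of the disconnections

16 from 15. The two O–benzyl bonds on rings B and C are cut last. One protecting group for both phenols allows a single final deprotection and keeps acidic, oxidation-prone hydroxyls out of all organometallic steps. The forward step must cleave only benzyl–oxygen bonds and leave the methyl ether and the doubly benzylic C7 untouched.

15 from 14. The two C7–H bonds are traced back to a C7 carbonyl. A carbonyl at C7 is what the polyketide chain delivers, and it lets the C7–ring C bond be made by acyl substitution. The demand is deoxygenation of a hindered, hydrogen-bonded diaryl ketone without loss of the benzyl ethers; the ortho hydroxyl and para methoxy groups supply the cation stabilisation that an ionic reduction needs.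

14 from 11 and 12 (through 13). The bond between C7 and ring C is cut. The lactone carbonyl of 11 is C7 at the carboxyl level, and ring C becomes a simple para-substituted aryl nucleophile from a commercial bromide. The forward step must stop after one addition; collapse of the acetonide to a phenoxide next to the new ketone is relied on for that.

11 from 10. The O–CH3 bond on C1 is cut. In 10 the C3 oxygen is locked in the acetonide and the C1 hydroxyl is the only free one, so the methylation has no regiochemical choice. The only demand is a base mild enough to leave the lactone closed.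

10 from 8 (through 9). The ring bond C4–C5 is cut and the elements of water are restored at C5. A 1,2,3,5-tetrasubstituted arene becomes a linear diketone hanging on a dioxinone, and the position of every substituent is written into the chain. The forward step must fold only in the aldol sense and then aromatise.

8 from 6 and 3 (through 7). The bond C6–C5 inside the 1,3-diketone is cut, which separates the ring B fragment from the masked triketide. The forward step must acylate the terminal carbon of a dianion once only, which calls for an acyl donor that holds its tetrahedral adduct until work-up.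

6 from 4 (through 5). The bond C2–C1 is cut, leaving the commercial dioxinone and an acetyl donor. The forward step needs C-acylation at the terminal carbon of the dienolate.

3 from 2 and 2 from 1. The O–benzyl bond and then the amide C–N bond are cut. Lactone 1 already contains ring B with its ortho oxygen, Cb, Ca and the future C5 carbon at the acyl level. The forward steps are a ring-opening amidation and the etherification of the only acidic hydroxyl.

## Other disconnections considered

Alternative 1: The cut severs C5–Ca and C4–C7 together, turning ring A into an aryne and the two carbon substituents into one beta-keto ester. In the forward sense, fluoride would release the aryne from 3,5-dimethoxy-2-(trimethylsilyl)phenyl trifluoromethanesulfonate A2. The enolate carbon of methyl 3-[4-(benzyloxy)phenyl]-3-oxopropanoate A3 would add to C5, the aryl anion at C4 would close onto the ketone, and the four-membered alkoxide would open to methyl 2-{2-[4-(benzyloxy)benzoyl]-3,5-dimethoxyphenyl}acetate A1.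
- In its favour: two adjacent C–C bonds form in one operation, and the methoxy group next to the aryne should direct the nucleophile to the distal carbon C5. Ring C arrives with its C7 carbonyl already in place; on this point the alternative is better than the chosen plan, which needs a separate organomagnesium step for that bond.
- Against it: A1 carries both ring A oxygens as methyl ethers, so the C3 oxygen has to be unmasked selectively later. Chelation of a Lewis acid between the C7 ketone and the ortho methoxy group could do this, but it is one more step and one more selectivity that depends on a reagent.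
- Against it: Ca arrives as CH2CO2Me, so ring B must still be attached at Cb by ester adjustment, aryl-metal addition and deoxygenation, in a molecule whose benzophenone carbonyl competes for hydride and carbanions. A2 itself needs several steps.
- Comparison: on structure, both plans derive the ring A pattern from mechanism and neither creates a stereocentre. On mechanism, the alternative is the equal of the chosen plan in regiocontrol at the key step, but the differentiation of the oxygens is structural in 10 and reagent-dependent from A1. On step economy it would probably be longer by two to four steps.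

Alternative 2: The cut severs C5–Ca and the bond from Cb to ring B, giving three components. The aryllithium from 1-(benzyloxy)-2-[4-(benzyloxy)benzyl]-3-bromo-5-methoxybenzene A5 would add to a vinylboronic ester to give a borate. Under palladium catalysis with a ferrocenyl bisphosphine, the aryl triflate 2-(benzyloxy)phenyl trifluoromethanesulfonate A6 would trigger 1,2-migration of ring A from boron to Ca while ring B is delivered to Cb. The product would be 2-{1-{3-(benzyloxy)-2-[4-(benzyloxy)benzyl]-5-methoxyphenyl}-2-[2-(benzyloxy)phenyl]ethyl}-4,4,5,5-tetramethyl-1,3,2-dioxaborolane A4.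
- In its favour: the whole ethano bridge is assembled from a two-carbon unit with two new C–C bonds under mild conditions that tolerate benzyl ethers. In bonds formed per step and in modularity towards ring B it is better than the chosen plan.
- Against it: it does not touch the real difficulty. The regiocontrolled construction of ring A with its C3/C4/C5 array is only transferred to A5, whose synthesis would have to solve that problem by other means.
- Against it: the migrating aryl group and A6 are both ortho-substituted, which burdens the metallate shift. The boron and the stereocentre at Ca in A4 are unwanted and must be erased by protodeboronation before hydrogenolysis to 16, so a chiral ligand would be spent for nothing.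
- Comparison: on structure the chosen plan builds ring A and this one presupposes it. On mechanism the alternative forms more bonds in its key step. On step economy it should be longer once A5 is counted. The final hydrogenolysis is the same in both.

Alternative 3: The cut severs C4–C5 and C1–C2, giving a ketone and an enoate. With a potassium alkoxide, the benzyl-bearing alpha carbon of 4-[4-(benzyloxy)phenyl]butan-2-one A8 would add to the beta carbon of ethyl (2E)-5-[2-(benzyloxy)phenyl]pent-2-enoate A9. The methyl carbon would then acylate on the ester carbon to give trans-4-[4-(benzyloxy)benzyl]-5-{2-[2-(benzyloxy)phenyl]ethyl}cyclohexane-1,3-dione A7 (racemic).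
- In its favour: it forms the same C4–C5 bond as the chosen plan but in a convergent union of two simple fragments. A8 is one benzylation away from a commercial phenolic ketone, and A9 should be reachable from 1 in about three steps.
- In its favour: ring C is in place from the start, so no late aryl addition or ketone reduction is needed. In convergency it is better than the chosen plan, and in step count it could be equal or slightly better. It also needs no cryogenic dianion chemistry.
- Against it: the Michael donor must be the more substituted alpha carbon of A8 and not the methyl group. This rests on enolate equilibration and is not enforced by structure. A9 can also deconjugate under the basic conditions.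
- Against it: the carbonyls at C1 and C3 of A7 must be told apart for a single O-methylation, and only the lower steric hindrance at C1 helps there. A separate dehydrogenation is needed to reach the arene, and the two stereocentres of A7 are made only to be destroyed.
- Comparison: on structure the chosen plan fixes the oxygen differentiation through the acetonide, whereas the alternative leaves it to selectivity. On mechanism the chosen aromatisation is redox-neutral and the alternative needs an oxidant. On step economy the alternative is equal or somewhat better, at the price of two regiochemical uncertainties.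

Key step: step 5

Remark: 8 is drawn as its triketo tautomer; it is expected to exist largely in enol forms and is carried into step 5 without prolonged storage.

## Steps

Step 1
Reactants: 1 3,4-dihydrocoumarin
Product: 2 3-(2-hydroxyphenyl)-N-methoxy-N-methylpropanamide
Conditions: MeNH(OMe)·HCl, AlMe3, CH2Cl2, 0 °C → rt; aq. HCl
Reagents that add atoms: N,O-dimethylhydroxylamine hydrochloride, CNOC.Cl
Why: Weinreb amidation of a lactone by an aluminium amide formed in the flask; the aryl ester is a reactive acyl donor, the phenoxide is a good leaving group, and the N-methoxy-N-methylamide does not react further.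

Step 2
Reactants: 2 3-(2-hydroxyphenyl)-N-methoxy-N-methylpropanamide
Product: 3 3-[2-(benzyloxy)phenyl]-N-methoxy-N-methylpropanamide
Conditions: BnBr, K2CO3, DMF, rt
Reagents that add atoms: benzyl bromide, BrCc1ccccc1
Why: Williamson ether synthesis on the only acidic hydroxyl; the amide is inert to carbonate, and alkylation of the phenoxide should be much faster than any return to the lactone.

Step 3
Reactants: 4 2,2,6-trimethyl-4H-1,3-dioxin-4-one
Product: 6 2,2-dimethyl-6-(2-oxopropyl)-4H-1,3-dioxin-4-one, via lithium dioxinone dienolate 5 (not isolated)
Conditions: LiN(SiMe3)2, THF, −78 °C; AcCl (0.5 equiv), −78 °C; 1 M HCl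
Reagents that add atoms: acetyl chloride, CC(Cl)=O
Why: Claisen-type C-acylation of a vinylogous ester dienolate, which reacts with the acid chloride at its terminal carbon; 4 is used in twofold excess because the product is more acidic than 4 and takes up a second equivalent of 5.

Step 4
Reactants: 6 2,2-dimethyl-6-(2-oxopropyl)-4H-1,3-dioxin-4-one; 3 3-[2-(benzyloxy)phenyl]-N-methoxy-N-methylpropanamide
Product: 8 6-{6-[2-(benzyloxy)phenyl]-2,4-dioxohexyl}-2,2-dimethyl-4H-1,3-dioxin-4-one, via dilithium dienediolate 7 (not isolated)
Conditions: LiN(iPr)2 (2.1 equiv per 6), THF, −78 °C; then 3, −78 → −40 °C; 1 M HCl to pH 3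
Reagents that add atoms: none
Why: Crossed Claisen-type acylation of a 1,3-dicarbonyl dianion with a Weinreb amide; the second deprotonation takes place at the terminal methyl, the dianion reacts at that more basic carbon, and the chelated tetrahedral adduct releases the 1,3-diketone only on acidic quench, so over-addition is excluded.

Step 5
Reactants: 8 6-{6-[2-(benzyloxy)phenyl]-2,4-dioxohexyl}-2,2-dimethyl-4H-1,3-dioxin-4-one
Product: 10 5-{2-[2-(benzyloxy)phenyl]ethyl}-7-hydroxy-2,2-dimethyl-4H-1,3-benzodioxin-4-one, via aldol adduct 9 (not isolated)
Conditions: Et3N, CH2Cl2, rt; then 1 M HCl wash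
Reagents that add atoms: none
Why: This is the base-induced intramolecular aldol condensation and aromatisation of a diketo-dioxinone, the laboratory counterpart of the aldol folding of a tetraketide and a known way to resorcylate acetonides. Et3N removes a proton from the C2 methylene between the C1 ketone and the dioxinone, giving a vinylogous enolate whose nucleophilic carbon is the dioxinone alpha carbon C4. C4 adds to the C5 ketone, the only carbonyl within reach of a six-membered transition state, in a 6-(enolendo)-exo-trig closure that forms the C4–C5 bond and the carbocycle of ring A in 9. Loss of water across C5–C6 and enolisation of the C1 carbonyl then give the arene 10, and the gain of aromaticity makes the sequence irreversible. The carbinol carbon of 9 is a transient racemic centre that disappears on dehydration, so no stereocontrol is required. The selectivity that matters is aldol closure over Claisen or lactone closure, and the dioxinone secures it: C7 is a poorly electrophilic vinylogous carbonate carbon, the C3 oxygen cannot act as a nucleophile, and C3 is an enol ether carbon that the weakly acidic Ca position does not attack. The product keeps the C3 oxygen and C7 locked in the acetonide and leaves the C1 hydroxyl free.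

Step 6
Reactants: 10 5-{2-[2-(benzyloxy)phenyl]ethyl}-7-hydroxy-2,2-dimethyl-4H-1,3-benzodioxin-4-one
Product: 11 5-{2-[2-(benzyloxy)phenyl]ethyl}-7-methoxy-2,2-dimethyl-4H-1,3-benzodioxin-4-one
Conditions: MeI, K2CO3, acetone, rt
Reagents that add atoms: iodomethane, CI
Why: Williamson O-methylation of the only free hydroxyl, which is para to the lactone carbonyl and therefore acidic; the C3 oxygen is part of the acetonide, so the regiochemistry is fixed by structure.

Step 7
Reactants: 11 5-{2-[2-(benzyloxy)phenyl]ethyl}-7-methoxy-2,2-dimethyl-4H-1,3-benzodioxin-4-one; 12 1-(benzyloxy)-4-bromobenzene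
Product: 14 [4-(benzyloxy)phenyl]{2-{2-[2-(benzyloxy)phenyl]ethyl}-6-hydroxy-4-methoxyphenyl}methanone, via 4-(benzyloxy)phenylmagnesium bromide 13 (not isolated)
Conditions: 12, Mg, THF, reflux; then 11, THF, 0 °C → rt (3 equiv of 13); 1 M HCl
Reagents that add atoms: none
Why: Grignard formation followed by nucleophilic acyl substitution on the lactone; the tetrahedral adduct collapses with loss of acetone to a magnesium phenoxide chelated to the new ketone, and this chelate plus the two ortho substituents should block a second addition. About three equivalents of 13 are planned because the liberated acetone consumes reagent.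

Step 8
Reactants: 14 [4-(benzyloxy)phenyl]{2-{2-[2-(benzyloxy)phenyl]ethyl}-6-hydroxy-4-methoxyphenyl}methanone
Product: 15 3-{2-[2-(benzyloxy)phenyl]ethyl}-2-[4-(benzyloxy)benzyl]-5-methoxyphenol
Conditions: Et3SiH, CF3CO2H, CH2Cl2, 0 °C → rt
Reagents that add atoms: none
Why: Ionic hydrogenation (Kursanov–Parnes reduction): the protonated ketone accepts hydride, the benzhydrol ionises to a cation stabilised by the ortho hydroxyl, para methoxy and para benzyloxy groups, and a second hydride gives the methylene; benzyl aryl ethers should survive dilute CF3CO2H for the short time needed, and the silane would intercept any benzyl cation.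

Step 9
Reactants: 15 3-{2-[2-(benzyloxy)phenyl]ethyl}-2-[4-(benzyloxy)benzyl]-5-methoxyphenol
Product: 16 2-(4-hydroxybenzyl)-3-[2-(2-hydroxyphenyl)ethyl]-5-methoxyphenol
Conditions: H2 (1 atm), 10% Pd/C, EtOAc–MeOH, rt
Reagents that add atoms: none
Why: Catalytic hydrogenolysis of both benzyl aryl ethers; the methyl ether, the diarylmethane and the arenes are inert at one atmosphere and room temperature.

## Compound list

1 | 3,4-dihydrocoumarin | O=C1CCc2ccccc2O1 | starting material
2 | 3-(2-hydroxyphenyl)-N-methoxy-N-methylpropanamide | CON(C)C(=O)CCc1ccccc1O | intermediate
3 | 3-[2-(benzyloxy)phenyl]-N-methoxy-N-methylpropanamide | CON(C)C(=O)CCc1ccccc1OCc1ccccc1 | intermediate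
4 | 2,2,6-trimethyl-4H-1,3-dioxin-4-one | CC1=CC(=O)OC(C)(C)O1 | starting material
5 | lithium 2,2-dimethyl-6-methylidene-6H-1,3-dioxin-4-olate | [Li]OC1=CC(=C)OC(C)(C)O1 | intermediate (not isolated)
6 | 2,2-dimethyl-6-(2-oxopropyl)-4H-1,3-dioxin-4-one | CC(=O)CC1=CC(=O)OC(C)(C)O1 | intermediate
7 | dilithium 1-(2,2-dimethyl-4-oxido-6H-1,3-dioxin-6-ylidene)prop-2-en-2-olate | C=C(O[Li])C=C1C=C(O[Li])OC(C)(C)O1 | intermediate (not isolated)
8 | 6-{6-[2-(benzyloxy)phenyl]-2,4-dioxohexyl}-2,2-dimethyl-4H-1,3-dioxin-4-one | CC1(C)OC(=O)C=C(CC(=O)CC(=O)CCc2ccccc2OCc2ccccc2)O1 | intermediate
9 | 5-{2-[2-(benzyloxy)phenyl]ethyl}-5-hydroxy-2,2-dimethyl-5,6-dihydro-4H-1,3-benzodioxine-4,7(8H)-dione (racemic) | CC1(C)OC(=O)C2=C(CC(=O)CC2(O)CCc2ccccc2OCc2ccccc2)O1 | intermediate (not isolated)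
10 | 5-{2-[2-(benzyloxy)phenyl]ethyl}-7-hydroxy-2,2-dimethyl-4H-1,3-benzodioxin-4-one | CC1(C)OC(=O)c2c(CCc3ccccc3OCc3ccccc3)cc(O)cc2O1 | intermediate
11 | 5-{2-[2-(benzyloxy)phenyl]ethyl}-7-methoxy-2,2-dimethyl-4H-1,3-benzodioxin-4-one | CC1(C)OC(=O)c2c(CCc3ccccc3OCc3ccccc3)cc(OC)cc2O1 | intermediate
12 | 1-(benzyloxy)-4-bromobenzene | Brc1ccc(OCc2ccccc2)cc1 | starting material
13 | [4-(benzyloxy)phenyl]magnesium bromide | Br[Mg]c1ccc(OCc2ccccc2)cc1 | intermediate (not isolated)
14 | [4-(benzyloxy)phenyl]{2-{2-[2-(benzyloxy)phenyl]ethyl}-6-hydroxy-4-methoxyphenyl}methanone | COc1cc(O)c(C(=O)c2ccc(OCc3ccccc3)cc2)c(CCc2ccccc2OCc2ccccc2)c1 | intermediate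
15 | 3-{2-[2-(benzyloxy)phenyl]ethyl}-2-[4-(benzyloxy)benzyl]-5-methoxyphenol | COc1cc(O)c(Cc2ccc(OCc3ccccc3)cc2)c(CCc2ccccc2OCc2ccccc2)c1 | intermediate
16 | 2-(4-hydroxybenzyl)-3-[2-(2-hydroxyphenyl)ethyl]-5-methoxyphenol | COc1cc(O)c(Cc2ccc(O)cc2)c(CCc2ccccc2O)c1 | target

## Step count and least certain steps

Total step count: 9. Longest linear sequence: 8 steps (steps 1, 2, 4, 5, 6, 7, 8 and 9, from 1 to 16); step 3 supplies the second branch.

Step 5 (key step). The most likely failure is stalling at the aldol stage through slow dehydration of 9, or diversion of the enolised polycarbonyl chain into O-cyclisation or retro-Claisen fragmentation, because 8 has several enolisable sites and limited stability. The fallback closes ring A on an open-chain ester instead of the dioxinone.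
- Setting out from 8, heating in toluene with allyl alcohol (110 °C) should expel acetone by retro-hetero-Diels–Alder reaction. The alcohol would trap the acylketene as prop-2-en-1-yl 9-[2-(benzyloxy)phenyl]-3,5,7-trioxononanoate F1.
- Mild base (Cs2CO3, THF, then dilute acid) should fold F1 by the same C4-to-C5 aldol to prop-2-en-1-yl 2-{2-[2-(benzyloxy)phenyl]ethyl}-4,6-dihydroxybenzoate F2.
- Deallylation (Pd(PPh3)4, morpholine, THF) would give 2-{2-[2-(benzyloxy)phenyl]ethyl}-4,6-dihydroxybenzoic acid F3. Acetone with SOCl2 and DMAP in DME should then close the acetonide and return to the route at 10.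
- The price is that the aldol mode is then favoured only by the mild base and no longer enforced by the mask.

Step 4. Proton transfer from the alpha-methylene of 3 to the strongly basic dianion, or O-acylation, could lower conversion, and 8 could decompose on purification. The fallback replaces the acylation by an aldol addition and an oxidation.
- Setting out from 3 and 6, reduction of 3 (iBu2AlH, THF, −78 °C) would give 3-[2-(benzyloxy)phenyl]propanal F4.
- Dianion 7, generated from 6 as before, should add to F4 much faster than it exchanges protons. The product would be 6-{6-[2-(benzyloxy)phenyl]-4-hydroxy-2-oxohexyl}-2,2-dimethyl-4H-1,3-dioxin-4-one F5 (racemic).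
- Dess–Martin oxidation of F5 would return to the route at 8.

Step 7. Addition to a carbonyl flanked by the ring oxygen and the C5 side chain could be incomplete, or a second addition to the freed ketone could occur before the phenoxide chelate forms; the released acetone also consumes reagent. The fallback lowers C7 to the aldehyde level first.
- Setting out from 11, iBu2AlH (CH2Cl2, −78 °C) should stop at an aluminium-chelated hemiacetal. On work-up this would lose acetone and give 2-{2-[2-(benzyloxy)phenyl]ethyl}-6-hydroxy-4-methoxybenzaldehyde F6.
- Excess 13 should add to F6 to give 3-{2-[2-(benzyloxy)phenyl]ethyl}-2-{[4-(benzyloxy)phenyl](hydroxy)methyl}-5-methoxyphenol F7 (racemic).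
- The ortho-hydroxy benzhydrol F7 should ionise under very mild acid, so Et3SiH with a little CF3CO2H at −20 °C would return to the route at 15, bypassing step 8.

Step 8. The carbonyl is twisted out of conjugation and hydrogen-bonded, so reduction could be sluggish. Longer exposure to acid invites loss of a benzyl group or its migration onto the electron-rich ring A. The fallback avoids acid altogether.
- Setting out from 14, ClCO2Et and Et3N (THF, 0 °C) would give 2-[4-(benzyloxy)benzoyl]-3-{2-[2-(benzyloxy)phenyl]ethyl}-5-methoxyphenyl ethyl carbonate F8.
- NaBH4 in aqueous THF should reduce the ketone of F8. The carbonate would then migrate to the new alkoxide, elimination would give an ortho-quinone methide, and a second hydride would reduce it, returning to the route at 15.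

## Further compounds

F1 | step 5 | prop-2-en-1-yl 9-[2-(benzyloxy)phenyl]-3,5,7-trioxononanoate | C=CCOC(=O)CC(=O)CC(=O)CC(=O)CCc1ccccc1OCc1ccccc1
F2 | step 5 | prop-2-en-1-yl 2-{2-[2-(benzyloxy)phenyl]ethyl}-4,6-dihydroxybenzoate | C=CCOC(=O)c1c(O)cc(O)cc1CCc1ccccc1OCc1ccccc1
F3 | step 5 | 2-{2-[2-(benzyloxy)phenyl]ethyl}-4,6-dihydroxybenzoic acid | OC(=O)c1c(O)cc(O)cc1CCc1ccccc1OCc1ccccc1
F4 | step 4 | 3-[2-(benzyloxy)phenyl]propanal | O=CCCc1ccccc1OCc1ccccc1
F5 | step 4 | 6-{6-[2-(benzyloxy)phenyl]-4-hydroxy-2-oxohexyl}-2,2-dimethyl-4H-1,3-dioxin-4-one (racemic) | CC1(C)OC(=O)C=C(CC(=O)CC(O)CCc2ccccc2OCc2ccccc2)O1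
F6 | step 7 | 2-{2-[2-(benzyloxy)phenyl]ethyl}-6-hydroxy-4-methoxybenzaldehyde | COc1cc(O)c(C=O)c(CCc2ccccc2OCc2ccccc2)c1
F7 | step 7 | 3-{2-[2-(benzyloxy)phenyl]ethyl}-2-{[4-(benzyloxy)phenyl](hydroxy)methyl}-5-methoxyphenol (racemic) | COc1cc(O)c(C(O)c2ccc(OCc3ccccc3)cc2)c(CCc2ccccc2OCc2ccccc2)c1
F8 | step 8 | 2-[4-(benzyloxy)benzoyl]-3-{2-[2-(benzyloxy)phenyl]ethyl}-5-methoxyphenyl ethyl carbonate | CCOC(=O)Oc1cc(OC)cc(CCc2ccccc2OCc2ccccc2)c1C(=O)c1ccc(OCc2ccccc2)cc1
A1 | alternative 1 | methyl 2-{2-[4-(benzyloxy)benzoyl]-3,5-dimethoxyphenyl}acetate | COC(=O)Cc1cc(OC)cc(OC)c1C(=O)c1ccc(OCc2ccccc2)cc1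
A2 | alternative 1 | 3,5-dimethoxy-2-(trimethylsilyl)phenyl trifluoromethanesulfonate | COc1cc(OC)c([Si](C)(C)C)c(OS(=O)(=O)C(F)(F)F)c1
A3 | alternative 1 | methyl 3-[4-(benzyloxy)phenyl]-3-oxopropanoate | COC(=O)CC(=O)c1ccc(OCc2ccccc2)cc1
A4 | alternative 2 | 2-{1-{3-(benzyloxy)-2-[4-(benzyloxy)benzyl]-5-methoxyphenyl}-2-[2-(benzyloxy)phenyl]ethyl}-4,4,5,5-tetramethyl-1,3,2-dioxaborolane (one enantiomer drawn, either or the racemate serves) | COc1cc(OCc2ccccc2)c(Cc2ccc(OCc3ccccc3)cc2)c(c1)[C@@H](Cc1ccccc1OCc1ccccc1)B1OC(C)(C)C(C)(C)O1
A5 | alternative 2 | 1-(benzyloxy)-2-[4-(benzyloxy)benzyl]-3-bromo-5-methoxybenzene | COc1cc(Br)c(Cc2ccc(OCc3ccccc3)cc2)c(OCc2ccccc2)c1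
A6 | alternative 2 | 2-(benzyloxy)phenyl trifluoromethanesulfonate | O=S(=O)(Oc1ccccc1OCc1ccccc1)C(F)(F)F
A7 | alternative 3 | trans-4-[4-(benzyloxy)benzyl]-5-{2-[2-(benzyloxy)phenyl]ethyl}cyclohexane-1,3-dione (racemic, one enantiomer drawn) | O=C1CC(=O)[C@@H](Cc2ccc(OCc3ccccc3)cc2)[C@H](CCc2ccccc2OCc2ccccc2)C1
A8 | alternative 3 | 4-[4-(benzyloxy)phenyl]butan-2-one | CC(=O)CCc1ccc(OCc2ccccc2)cc1
A9 | alternative 3 | ethyl (2E)-5-[2-(benzyloxy)phenyl]pent-2-enoate | CCOC(=O)/C=C/CCc1ccccc1OCc1ccccc1
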